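(Readings and results stem from a simulated flask for substances that don't exist; scatter was added.)

At 40.0 h the eta run, charged at 0.33 M, held 39.9% substrate and 21.6% over-reaction product. At the same time the delta run, charged with more at 0.49 M, held 38.7% and 21.3%. These percentages barely move with the charge, as first-order steps from substrate to ring and from ring to over-reaction product would have it, so north and south-east can be reckoned from constants read in the eta run.

| flask | substrate | remark | time |
|---|---|---|---|
| eta | 0.33 M | run made earlier |  |
| delta | 0.49 M | run made earlier |  |
| north | 0.66 M |  | 2.5 d |
| south-east | 0.66 M |  | 3.0 d |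

| run | time / h | open dimer / % | substrate / % | ring / % | over-reaction product / % |
|---|---|---|---|---|---|
| eta | 5.00 | 1.5 | 88.1 | 9.4 | 0.7 |
| eta | 12.0 | 2.9 | 73.9 | 18.5 | 2.8 |
| eta | 25.0 | 5.3 | 54.8 | 29.1 | 10.8 |
| eta | 40.0 | 6.2 | 39.9 | 32.4 | 21.6 |
| delta | 3.00 | 1.3 | 92.0 | 5.8 | 0.3 |
| delta | 6.00 | 2.6 | 85.7 | 10.9 | 1.0 |
| delta | 15.0 | 5.5 | 67.9 | 21.8 | 4.4 |
| delta | 40.0 | 8.5 | 38.7 | 31.0 | 21.3 |

(scatter of a reading: 0.3 percentage points)

* which of these there is most of at the end, counted by the substrate in it, north (substrate / over-reaction product / ring / open dimer)
* which of these there is most of at the end, counted by the substrate in it, south-east (substrate / over-reaction product / ring / open dimer)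
* the largest of these amounts at the end, in percent of the substrate charged, north
* the largest of these amounts at the end, in percent of the substrate charged, south-east

- percent here means substrate units held: one open dimer counts as two
- what was read earlier has a scatter of 0.3 percentage points, one standard deviation
- a reading or a percentage of ring counts all its forms, free or not

Over the first 5.00 h of the eta run, ring and product together reached 10.1% while substrate averaged 94.0%, which reads as 0.0215 h⁻¹ for the closing step. Between 25.0 h and 40.0 h, product gained 11 percentage points on a mean ring of 30.8%, which reads as 0.0234 h⁻¹ for the step onward. The two lie close, so one mean constant of 0.0224 h⁻¹ serves both.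

North, read at 2.5 d, then stands at 1.35 by the turnover count, n, a batch Damköhler number: the constant times the time, which is the time measured in mean lifetimes of one step. A unit has taken no step with probability exp(−n), exactly one with n·exp(−n), and both with the remainder. Open dimer stands outside this count; its 8.5% in the delta run, scaled to 0.66 M, sets aside about 11.4%.

My reckoning for north is thus substrate 23.0%, ring 31.0% and product 34.5%. South-east, at 1.62 turnovers, has substrate 17.6%, ring 28.4% and product 42.5%. Product therefore holds more than any other species in north and in south-east.

The forecast agrees that “Over-reaction product leads at both times”, with higher amounts of 36% and 43.5%.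

North gives over-reaction product at 35.0%, and south-east gives over-reaction product at 42.7%.

    substrate ⇌ ring (K = 19.9, k = 3.53 × 10⁻⁴ min⁻¹)
    2 substrate ⇌ open dimer (K = 3.90 M⁻¹, k = 9.29 × 10⁻⁵ M⁻¹ min⁻¹)
    crystals ⇌ ring, rate k3*(cs3 - [ring]) while solid is left; crystals form when [ring] > cs3 (solubility = 0.320 M, k = 0.00440 min⁻¹)
    ring → over-reaction product (k = 3.94 × 10⁻⁴ min⁻¹)

In north, the half-life of ring by its loss to over-reaction product, 1.2 d, lies close to that of substrate by the making of ring, 1.4 d (forward rate alone), and these steps count 1.42 and 1.27 turnovers respectively, on either side of the reckoned 1.35. Ring in north is made 2.10 times faster than it is used at 0.812 d, but at 0.704 of its use at 2.50 d. The same flask read at 4.0 d counts 2.15 turnovers, which reckons product at 56.2%, and it holds 55.6%.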